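A direct plan would make the α-methylene lactone first and close the carbocycle last.
It would couple two small fragments to the bromomethyl butenolide A1 (chromium/nickel coupling, lactonisation, bromination).
An intermolecular chromium allylation would then add the C2–C6 arm, and esterification would give seco ester A2.
A palladium/copper coupling of the thioester with the terminal alkyne would close ynone A3, whose C10 hydroxyl would add to the triple bond to form the furanone.
Weakest would be this last acyl–alkynyl ring closure: a cyclisation without precedent to a strained ten-membered enynone, run on the most precious intermediate, with thiolate set free beside an α-methylene lactone and an epoxy ester.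
Second, the intermolecular allylation would have to set the C6 carbinol from the C8 centre alone, so C6 would rest on a small transition-state preference and could not be corrected once acylated.
Third, the coupling that sets C8 would need more than one equivalent of a chiral ligand, and its thioester would have to survive two chromium steps as a spectator.

**Plan of the new route**
The retrosynthesis cuts, in this order: the C6 ester; the C7–C8 bond together with the lactone C12–O bond (one operation); the C11–C13 and C6–C7 bonds of the side arm; the furanone O–C3 bond; the C1–C2 bond.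
Forward, the 3(2H)-furanone (ring B) arises first on an open, unstrained chain; the ten-membered carbocycle (ring A) and the lactone (ring C) then arise together.
Enabling feature: C7 is the γ-carbon of a 2-carboxyallyl unit C13–C11(C12)=C7 and C8 is the carbinol carbon that carries the lactone oxygen, so the C7–C8 bond with the exo-methylene lactone is the retron of an allylmetal–aldehyde addition; the planar furanone and the Z-C4=C5 bond hold C6 and C9 close.
No cyclic ynone and no acyl–alkynyl closure occur; C6 is set by a catalyst before the ring exists and then directs C7 and C8, which form together; no thioester is carried.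
(S)-Lactic acid gives C10, (R)-2-methylglycidol the epoxy ester, and commercial (Z)-3-methylpent-2-en-4-yn-1-ol brings C2–C6 with the Z geometry.

Key step: step 12

Assumption: (S,S)-ProPhenol is taken to deliver the alkynyl group to the face of enal 15 that gives the (R)-carbinol; should the sense be the opposite with this Z-enal, (R,R)-ProPhenol is used.

Step 1
Reactants: 1 (S)-lactic acid; 2 pivalaldehyde
Product: 3 (2S,5S)-2-tert-butyl-5-methyl-1,3-dioxolan-4-one
Conditions: TsOH·H2O (cat.), H2SO4 (cat.), pentane, reflux, Dean–Stark; recryst. Et2O/pentane, −78 °C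
Reagents that add atoms: none
Why: Acid-catalysed acetalisation gives the thermodynamically favoured cis-dioxolanone, so the lactate centre fixes the acetal carbon that later relays the chirality (self-regeneration of stereocentres).

Step 2
Reactants: 3 (2S,5S)-2-tert-butyl-5-methyl-1,3-dioxolan-4-one; 4 allyl bromide
Product: 6 (2S,5R)-2-tert-butyl-5-methyl-5-(prop-2-en-1-yl)-1,3-dioxolan-4-one, via lithium enolate 5 (not isolated)
Conditions: LiN(i-Pr)2 (1.1 equiv), THF, −78 °C; then 4, −78 → −20 °C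
Reagents that add atoms: none
Why: Enolate alkylation occurs on the face anti to the tert-butyl group and sets the quaternary C10 centre; the allyl terminus serves as a masked C8 aldehyde.

Step 3
Reactants: 7 (2Z)-3-methylpent-2-en-4-yn-1-ol
Product: 8 (2Z)-3-methylpent-2-en-4-ynal
Conditions: MnO2 (15 equiv), CH2Cl2, rt, dark
Reagents that add atoms: none
Why: MnO2 oxidises the allylic alcohol to the enal (allylic oxidation) without touching the alkyne or the Z double bond.

Step 4
Reactants: 8 (2Z)-3-methylpent-2-en-4-ynal; 9 triethyl orthoformate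
Product: 10 (3Z)-5,5-diethoxy-3-methylpent-3-en-1-yne
Conditions: 9 (1.5 equiv), EtOH, NH4NO3 (cat.), rt
Reagents that add atoms: none
Why: Acid-catalysed acetalisation masks C6 as a base-stable diethyl acetal so that the alkyne can be lithiated.

Step 5
Reactants: 10 (3Z)-5,5-diethoxy-3-methylpent-3-en-1-yne; 6 (2S,5R)-2-tert-butyl-5-methyl-5-(prop-2-en-1-yl)-1,3-dioxolan-4-one
Product: 13 (4R,8Z)-10,10-diethoxy-4-hydroxy-4,8-dimethyldeca-1,8-dien-6-yn-5-one, via lithium acetylide 11 (not isolated), via lithium hemiketal alkoxide 12 (not isolated)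
Conditions: 10, n-BuLi (1.0 equiv), THF, −78 °C; then 6 (1.2 equiv), −78 → −40 °C; aq. NH4Cl
Reagents that add atoms: none
Why: In a nucleophilic acyl substitution the acetylide adds once to the acetal-ester carbonyl, and the tetrahedral intermediate, stable in the cold, collapses on work-up with loss of pivalaldehyde to the open-chain α′-hydroxy ynone (C1–C2 bond) without touching C10.

Step 6
Reactants: 13 (4R,8Z)-10,10-diethoxy-4-hydroxy-4,8-dimethyldeca-1,8-dien-6-yn-5-one
Product: 15 (2Z)-3-[(5R)-5-methyl-4-oxo-5-(prop-2-en-1-yl)-4,5-dihydrofuran-2-yl]but-2-enal, via furanone acetal 14 (not isolated)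
Conditions: Ph3PAuNTf2 (2 mol%), toluene, rt; then PPTS (10 mol%), acetone/H2O (10:1), rt
Reagents that add atoms: water, O
Why: Activation of the ynone by monovalent gold triggers 5-endo-dig addition of the C10 hydroxyl to C3 (cycloisomerisation of an α′-hydroxy ynone to a 3(2H)-furanone) on an unstrained chain, and mild acid hydrolysis then unveils the Z-enal at C6.

Step 7
Reactants: 15 (2Z)-3-[(5R)-5-methyl-4-oxo-5-(prop-2-en-1-yl)-4,5-dihydrofuran-2-yl]but-2-enal; 16 methyl propiolate
Product: 18 methyl (4R,5Z)-4-hydroxy-6-[(5R)-5-methyl-4-oxo-5-(prop-2-en-1-yl)-4,5-dihydrofuran-2-yl]hept-5-en-2-ynoate, via methylzinc acetylide 17 (not isolated)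
Conditions: (S,S)-ProPhenol (20 mol%), Ph3P=O (40 mol%), Me2Zn (3 equiv), 16 (3 equiv), toluene, 4 °C; aq. NH4Cl
Reagents that add atoms: none
Why: Catalytic enantioselective alkynylation of an enal (zinc–ProPhenol addition of a zinc propiolate) forms C6–C7 and sets the C6 carbinol (R) under ligand control, the remote C10 centre having no influence.

Step 8
Reactants: 18 methyl (4R,5Z)-4-hydroxy-6-[(5R)-5-methyl-4-oxo-5-(prop-2-en-1-yl)-4,5-dihydrofuran-2-yl]hept-5-en-2-ynoate
Product: 19 methyl (4R,5Z)-4-[(tert-butyldimethylsilyl)oxy]-6-[(5R)-5-methyl-4-oxo-5-(prop-2-en-1-yl)-4,5-dihydrofuran-2-yl]hept-5-en-2-ynoate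
Conditions: TBSOTf (1.3 equiv), 2,6-lutidine (2 equiv), CH2Cl2, −78 °C
Reagents that add atoms: tert-butyldimethylsilyl triflate, CC(C)(C)[Si](C)(C)OS(=O)(=O)C(F)(F)F
Why: Silylation turns the C6 oxygen into a poor leaving group that can neither lactonise onto C12 nor be expelled from the later allylmetal.

Step 9
Reactants: 19 methyl (4R,5Z)-4-[(tert-butyldimethylsilyl)oxy]-6-[(5R)-5-methyl-4-oxo-5-(prop-2-en-1-yl)-4,5-dihydrofuran-2-yl]hept-5-en-2-ynoate
Product: 21 methyl (2Z,4R,5Z)-4-[(tert-butyldimethylsilyl)oxy]-2-(hydroxymethyl)-6-[(5R)-5-methyl-4-oxo-5-(prop-2-en-1-yl)-4,5-dihydrofuran-2-yl]hepta-2,5-dienoate, via α-aluminoenoate 20 (not isolated)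
Conditions: i-Bu2AlH (1.3 equiv), N-methylmorpholine N-oxide (1.5 equiv), THF, 0 °C; then (CH2O)n (excess), 0 °C → rt; aq. Rochelle salt
Reagents that add atoms: formaldehyde (as paraformaldehyde), C=O
Why: The amine-oxide-complexed hydride adds 1,4 to the ynoate in syn fashion (hydrogen on C7, aluminium on C11; vinylalumination), and the α-aluminoacrylate is trapped by formaldehyde to install C13 with C6 cis to the ester.

Step 10
Reactants: 21 methyl (2Z,4R,5Z)-4-[(tert-butyldimethylsilyl)oxy]-2-(hydroxymethyl)-6-[(5R)-5-methyl-4-oxo-5-(prop-2-en-1-yl)-4,5-dihydrofuran-2-yl]hepta-2,5-dienoate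
Product: 23 methyl (2Z,4R,5Z)-4-[(tert-butyldimethylsilyl)oxy]-2-(hydroxymethyl)-6-[(5R)-5-methyl-4-oxo-5-(2-oxoethyl)-4,5-dihydrofuran-2-yl]hepta-2,5-dienoate, via vicinal diol 22 (not isolated)
Conditions: OsO4 (2 mol%), NaIO4 (3 equiv), 2,6-lutidine (2 equiv), dioxane/H2O (3:1), 0 °C → rt
Reagents that add atoms: osmium tetroxide, O=[Os](=O)(=O)=O; sodium periodate, [Na+].[O-]I(=O)(=O)=O
Why: In this Lemieux–Johnson cleavage OsO4 dihydroxylates the only monosubstituted, electron-rich alkene (all others are trisubstituted and conjugated to carbonyl groups) and periodate cleaves the diol to the C8 aldehyde.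

Step 11
Reactants: 23 methyl (2Z,4R,5Z)-4-[(tert-butyldimethylsilyl)oxy]-2-(hydroxymethyl)-6-[(5R)-5-methyl-4-oxo-5-(2-oxoethyl)-4,5-dihydrofuran-2-yl]hepta-2,5-dienoate
Product: 24 methyl (2E,4R,5Z)-2-(bromomethyl)-4-[(tert-butyldimethylsilyl)oxy]-6-[(5R)-5-methyl-4-oxo-5-(2-oxoethyl)-4,5-dihydrofuran-2-yl]hepta-2,5-dienoate
Conditions: N-bromosuccinimide (1.3 equiv), Me2S (1.5 equiv), CH2Cl2, −20 → 0 °C; used at once
Reagents that add atoms: N-bromosuccinimide, O=C1CCC(=O)N1Br
Why: Corey–Kim bromination converts the allylic alcohol into the bromide under neutral conditions that tolerate the base-sensitive β-oxy aldehyde and the silyl ether.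

Step 12
Reactants: 24 methyl (2E,4R,5Z)-2-(bromomethyl)-4-[(tert-butyldimethylsilyl)oxy]-6-[(5R)-5-methyl-4-oxo-5-(2-oxoethyl)-4,5-dihydrofuran-2-yl]hepta-2,5-dienoate
Product: 27 (6R,7R,8S,10R,4Z)-6-[(tert-butyldimethylsilyl)oxy]-1-oxo-3,10-epoxygermacra-2,4,11(13)-trien-8,12-olide, via allylchromium dichloride 25 (not isolated), via hydroxy ester 26 (not isolated)
Conditions: CrCl2 (8 equiv), THF/DMF (10:1), syringe-pump addition to 2 mM, rt; aq. NH4Cl; then PPTS (cat.), CH2Cl2, rt
Reagents that add atoms: none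
Why: CrCl2 reduces the allylic bromide to the 2-(methoxycarbonyl)allylchromium species 25 (trivalent chromium), which adds through its γ-carbon C7 to the tethered C8 aldehyde in a six-membered chair transition state, and the chromium alkoxide of 26 then attacks the neighbouring ester and expels methanol (intramolecular Nozaki–Hiyama allylation, a Barbier-type macrocyclisation, followed by lactonisation). The closest known reaction type is the cyclisation of 2-(alkoxycarbonyl)allyl bromides onto aldehydes mediated by divalent chromium, which closes the ten-membered rings of germacranolides together with their trans α-methylene lactones. Ring A closes by C–C bond formation between an allylmetal and an aldehyde in a ten-membered ring in which the furanone and the Z-alkene already hold six ring atoms (C10, C1 to C5) rigid; ring C closes by 5-exo-trig acyl substitution. C8 versus C7: the allylchromium reagent equilibrates by 1,3-metal shift to the form with C6 trans to CH2Cr, and with the aldehyde chain (C9) equatorial the chair gives the anti adduct, that is the trans lactone (7R,8S). C7 versus C6: the C6–H bond eclipses the C7=C11 bond to avoid allylic 1,3-strain with the ester, and the tether delivers the aldehyde from the face of C5, anti to the silyloxy group, which gives the C6/C7 relationship of the target. The step needs aldehyde-over-ketone chemoselectivity (allylchromium reagents spare the vinylogous ester carbonyl), ring closure over oligomerisation (slow addition, high dilution) and no 1,4-elimination of the C6 oxygen, which its silyl ether secures.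

Step 13
Reactants: 27 (6R,7R,8S,10R,4Z)-6-[(tert-butyldimethylsilyl)oxy]-1-oxo-3,10-epoxygermacra-2,4,11(13)-trien-8,12-olide
Product: 28 (6R,7S,8S,10R,4Z)-6-hydroxy-1-oxo-3,10-epoxygermacra-2,4,11(13)-trien-8,12-olide
Conditions: HF·pyridine, pyridine, THF, 0 °C
Reagents that add atoms: none
Why: Buffered fluoride desilylation frees the C6 hydroxyl without base, so the α-methylene lactone is not attacked and the lactone does not migrate to O6 (the descriptor at C7 changes by priority only).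

Step 14
Reactants: 29 (R)-2-methylglycidol
Product: 31 (S)-2-methylglycidic acid, via epoxy aldehyde 30 (not isolated)
Conditions: TEMPO (10 mol%), PhI(OAc)2 (2.2 equiv), MeCN/H2O (1:1), 0 °C → rt
Reagents that add atoms: water, O
Why: Nitroxyl-catalysed oxidation takes the primary alcohol through the aldehyde hydrate to the acid without opening the epoxide; the descriptor changes from R to S by priority only.

Step 15
Reactants: 28 (6R,7S,8S,10R,4Z)-6-hydroxy-1-oxo-3,10-epoxygermacra-2,4,11(13)-trien-8,12-olide; 31 (S)-2-methylglycidic acid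
Product: 33 (6R,7R,8S,10R,4Z)-6-[(2S)-2-methyloxirane-2-carbonyloxy]-1-oxo-3,10-epoxygermacra-2,4,11(13)-trien-8,12-olide (CNP0321429.1), via mixed anhydride 32 (not isolated)
Conditions: 31, 2,4,6-Cl3C6H2COCl (1.2 equiv), Et3N (2.5 equiv), toluene, 0 °C; then 28, DMAP (1.5 equiv), 0 °C → rt
Reagents that add atoms: none
Why: Yamaguchi esterification through the mixed anhydride acylates the secondary allylic C6 hydroxyl with retention at C6 and at the epoxide carbon.

## Compound list

1 | (S)-lactic acid | C[C@H](O)C(=O)O | starting material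
2 | pivalaldehyde | CC(C)(C)C=O | starting material
3 | (2S,5S)-2-tert-butyl-5-methyl-1,3-dioxolan-4-one | C[C@@H]1O[C@H](C(C)(C)C)OC1=O | intermediate
4 | allyl bromide | C=CCBr | starting material
5 | lithium (2S)-2-tert-butyl-5-methyl-1,3-dioxol-4-olate | CC1=C([O-])O[C@@H](C(C)(C)C)O1.[Li+] | intermediate
6 | (2S,5R)-2-tert-butyl-5-methyl-5-(prop-2-en-1-yl)-1,3-dioxolan-4-one | C[C@]1(CC=C)O[C@H](C(C)(C)C)OC1=O | intermediate
7 | (2Z)-3-methylpent-2-en-4-yn-1-ol | C#C/C(C)=C\CO | starting material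
8 | (2Z)-3-methylpent-2-en-4-ynal | C#C/C(C)=C\C=O | intermediate
9 | triethyl orthoformate | CCOC(OCC)OCC | starting material
10 | (3Z)-5,5-diethoxy-3-methylpent-3-en-1-yne | C#C/C(C)=C\C(OCC)OCC | intermediate
11 | lithium (3Z)-5,5-diethoxy-3-methylpent-3-en-1-yn-1-ide | [Li+].[C-]#C/C(C)=C\C(OCC)OCC | intermediate
12 | lithium (2S,5R)-2-tert-butyl-4-[(3Z)-5,5-diethoxy-3-methylpent-3-en-1-yn-1-yl]-5-methyl-5-(prop-2-en-1-yl)-1,3-dioxolan-4-olate (mixture at C4) | C[C@]1(CC=C)O[C@H](C(C)(C)C)OC1([O-])C#C/C(C)=C\C(OCC)OCC.[Li+] | intermediate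
13 | (4R,8Z)-10,10-diethoxy-4-hydroxy-4,8-dimethyldeca-1,8-dien-6-yn-5-one | C=CC[C@@](C)(O)C(=O)C#C/C(C)=C\C(OCC)OCC | intermediate
14 | (2R)-5-[(2Z)-4,4-diethoxybut-2-en-2-yl]-2-methyl-2-(prop-2-en-1-yl)furan-3(2H)-one | C=CC[C@@]1(C)OC(=CC1=O)/C(C)=C\C(OCC)OCC | intermediate
15 | (2Z)-3-[(5R)-5-methyl-4-oxo-5-(prop-2-en-1-yl)-4,5-dihydrofuran-2-yl]but-2-enal | C=CC[C@@]1(C)OC(=CC1=O)/C(C)=C\C=O | intermediate
16 | methyl propiolate | C#CC(=O)OC | starting material
17 | methyl(3-methoxy-3-oxoprop-1-yn-1-yl)zinc | C[Zn]C#CC(=O)OC | intermediate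
18 | methyl (4R,5Z)-4-hydroxy-6-[(5R)-5-methyl-4-oxo-5-(prop-2-en-1-yl)-4,5-dihydrofuran-2-yl]hept-5-en-2-ynoate | C=CC[C@@]1(C)OC(=CC1=O)/C(C)=C\[C@@H](O)C#CC(=O)OC | intermediate
19 | methyl (4R,5Z)-4-[(tert-butyldimethylsilyl)oxy]-6-[(5R)-5-methyl-4-oxo-5-(prop-2-en-1-yl)-4,5-dihydrofuran-2-yl]hept-5-en-2-ynoate | C=CC[C@@]1(C)OC(=CC1=O)/C(C)=C\[C@@H](O[Si](C)(C)C(C)(C)C)C#CC(=O)OC | intermediate
20 | methyl (2E,4R,5Z)-4-[(tert-butyldimethylsilyl)oxy]-2-(diisobutylalumanyl)-6-[(5R)-5-methyl-4-oxo-5-(prop-2-en-1-yl)-4,5-dihydrofuran-2-yl]hepta-2,5-dienoate (amine oxide complex) | C=CC[C@@]1(C)OC(=CC1=O)/C(C)=C\[C@@H](O[Si](C)(C)C(C)(C)C)/C=C(\C(=O)OC)[Al](CC(C)C)CC(C)C | intermediate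
21 | methyl (2Z,4R,5Z)-4-[(tert-butyldimethylsilyl)oxy]-2-(hydroxymethyl)-6-[(5R)-5-methyl-4-oxo-5-(prop-2-en-1-yl)-4,5-dihydrofuran-2-yl]hepta-2,5-dienoate | C=CC[C@@]1(C)OC(=CC1=O)/C(C)=C\[C@@H](O[Si](C)(C)C(C)(C)C)/C=C(\C(=O)OC)CO | intermediate
22 | methyl (2Z,4R,5Z)-4-[(tert-butyldimethylsilyl)oxy]-6-[(5R)-5-(2,3-dihydroxypropyl)-5-methyl-4-oxo-4,5-dihydrofuran-2-yl]-2-(hydroxymethyl)hepta-2,5-dienoate (mixture of carbinol epimers) | OCC(O)C[C@@]1(C)OC(=CC1=O)/C(C)=C\[C@@H](O[Si](C)(C)C(C)(C)C)/C=C(\C(=O)OC)CO | intermediate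
23 | methyl (2Z,4R,5Z)-4-[(tert-butyldimethylsilyl)oxy]-2-(hydroxymethyl)-6-[(5R)-5-methyl-4-oxo-5-(2-oxoethyl)-4,5-dihydrofuran-2-yl]hepta-2,5-dienoate | O=CC[C@@]1(C)OC(=CC1=O)/C(C)=C\[C@@H](O[Si](C)(C)C(C)(C)C)/C=C(\C(=O)OC)CO | intermediate
24 | methyl (2E,4R,5Z)-2-(bromomethyl)-4-[(tert-butyldimethylsilyl)oxy]-6-[(5R)-5-methyl-4-oxo-5-(2-oxoethyl)-4,5-dihydrofuran-2-yl]hepta-2,5-dienoate | O=CC[C@@]1(C)OC(=CC1=O)/C(C)=C\[C@@H](O[Si](C)(C)C(C)(C)C)/C=C(\C(=O)OC)CBr | intermediate
25 | 2-(methoxycarbonyl)allylchromium dichloride derived from 24 (trivalent chromium) | O=CC[C@@]1(C)OC(=CC1=O)/C(C)=C\[C@@H](O[Si](C)(C)C(C)(C)C)/C=C(\C(=O)OC)C[Cr](Cl)Cl | intermediate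
26 | methyl (6R,7R,8S,10R,4Z)-6-[(tert-butyldimethylsilyl)oxy]-8-hydroxy-1-oxo-3,10-epoxygermacra-2,4,11(13)-trien-12-oate | O[C@H]1C[C@@]2(C)OC(=CC2=O)/C(C)=C\[C@@H](O[Si](C)(C)C(C)(C)C)[C@@H]1C(=C)C(=O)OC | intermediate
27 | (6R,7R,8S,10R,4Z)-6-[(tert-butyldimethylsilyl)oxy]-1-oxo-3,10-epoxygermacra-2,4,11(13)-trien-8,12-olide | C=C1C(=O)O[C@H]2C[C@@]3(C)OC(=CC3=O)/C(C)=C\[C@@H](O[Si](C)(C)C(C)(C)C)[C@H]12 | intermediate
28 | (6R,7S,8S,10R,4Z)-6-hydroxy-1-oxo-3,10-epoxygermacra-2,4,11(13)-trien-8,12-olide | C=C1C(=O)O[C@H]2C[C@@]3(C)OC(=CC3=O)/C(C)=C\[C@@H](O)[C@H]12 | intermediate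
29 | (R)-2-methylglycidol [(2R)-(2-methyloxiran-2-yl)methanol] | OC[C@]1(C)CO1 | starting material
30 | (2S)-2-methyloxirane-2-carbaldehyde | O=C[C@]1(C)CO1 | intermediate
31 | (S)-2-methylglycidic acid [(2S)-2-methyloxirane-2-carboxylic acid] | OC(=O)[C@]1(C)CO1 | intermediate
32 | (2S)-2-methyloxirane-2-carboxylic 2,4,6-trichlorobenzoic anhydride | O=C(OC(=O)[C@]1(C)CO1)c1c(Cl)cc(Cl)cc1Cl | intermediate
33 | (6R,7R,8S,10R,4Z)-6-[(2S)-2-methyloxirane-2-carbonyloxy]-1-oxo-3,10-epoxygermacra-2,4,11(13)-trien-8,12-olide (CNP0321429.1) | C=C1C(=O)O[C@H]2C[C@@]3(C)OC(=CC3=O)/C(C)=C\[C@@H](OC(=O)[C@]3(C)CO3)[C@H]12 | target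

Total step count: 15. Longest linear sequence: 12 steps (steps 1, 2, 5 to 13 and 15).

Steps most likely to fail:

Step 12. The allylchromium reagent may oligomerise, or the aldehyde may be attacked from the wrong face so that a cis lactone or the C7 epimer forms. The fallback sets out from hydroxy aldehyde 23. Acetylation (Ac2O, pyridine, DMAP cat.) would give methyl (2Z,4R,5Z)-2-[(acetyloxy)methyl]-4-[(tert-butyldimethylsilyl)oxy]-6-[(5R)-5-methyl-4-oxo-5-(2-oxoethyl)-4,5-dihydrofuran-2-yl]hepta-2,5-dienoate F1. Borylation with B2pin2 and Pd2(dba)3 (cat., zerovalent palladium) in DMSO/toluene would turn the acetate into the 2-(methoxycarbonyl)allyl pinacolboronate F2. This non-reducing allyl donor should add to the tethered aldehyde through the closed six-membered allylboration transition state on gentle warming (Sc(OTf)3 if needed). Acidic work-up would lactonise the resulting hydroxy ester 26 to 27, where the route is rejoined.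

Step 9. The hydride may attack the furanone carbonyl or the ester instead of adding 1,4 to the ynoate. The fallback sets out from ynoate 19 and uses no aluminium hydride. Syn-hydrostannation (Bu3SnH, Pd(PPh3)4 cat.) would place tin on C11 and give methyl (2E,4R,5Z)-4-[(tert-butyldimethylsilyl)oxy]-6-[(5R)-5-methyl-4-oxo-5-(prop-2-en-1-yl)-4,5-dihydrofuran-2-yl]-2-(tributylstannyl)hepta-2,5-dienoate F3. Iododestannylation (I2, CH2Cl2, 0 °C) would give with retention the corresponding methyl (2E,4R,5Z)-2-iodohepta-2,5-dienoate F4. Stille coupling with Bu3SnCH2OH (Pd(PPh3)4 cat., dioxane, 80 °C) would return the route at 21.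

Step 7. Facial selectivity may be poor or the addition slow with this Z-configured, β,β-disubstituted enal. The fallback sets out from enal 15. Addition of lithium methyl propiolate (methyl propiolate, LiN(SiMe3)2, THF, −78 °C) would give methyl (5Z)-4-hydroxy-6-[(5R)-5-methyl-4-oxo-5-(prop-2-en-1-yl)-4,5-dihydrofuran-2-yl]hept-5-en-2-ynoate as a mixture of C4 epimers F5. Lipase-catalysed acylation (Burkholderia cepacia lipase, vinyl acetate, hexane) is expected, from the empirical rule for a bulky alkenyl arm against a slim alkynyl arm, to acylate the (4S)-epimer to methyl (4S,5Z)-4-(acetyloxy)-6-[(5R)-5-methyl-4-oxo-5-(prop-2-en-1-yl)-4,5-dihydrofuran-2-yl]hept-5-en-2-ynoate F6. The (4R)-alcohol 18 would remain and the route is rejoined there.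

## Further compounds

F1 | step 12 | methyl (2Z,4R,5Z)-2-[(acetyloxy)methyl]-4-[(tert-butyldimethylsilyl)oxy]-6-[(5R)-5-methyl-4-oxo-5-(2-oxoethyl)-4,5-dihydrofuran-2-yl]hepta-2,5-dienoate | O=CC[C@@]1(C)OC(=CC1=O)/C(C)=C\[C@@H](O[Si](C)(C)C(C)(C)C)/C=C(\C(=O)OC)COC(C)=O
F2 | step 12 | methyl (2Z,4R,5Z)-4-[(tert-butyldimethylsilyl)oxy]-6-[(5R)-5-methyl-4-oxo-5-(2-oxoethyl)-4,5-dihydrofuran-2-yl]-2-[(4,4,5,5-tetramethyl-1,3,2-dioxaborolan-2-yl)methyl]hepta-2,5-dienoate | O=CC[C@@]1(C)OC(=CC1=O)/C(C)=C\[C@@H](O[Si](C)(C)C(C)(C)C)/C=C(\C(=O)OC)CB1OC(C)(C)C(C)(C)O1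
F3 | step 9 | methyl (2E,4R,5Z)-4-[(tert-butyldimethylsilyl)oxy]-6-[(5R)-5-methyl-4-oxo-5-(prop-2-en-1-yl)-4,5-dihydrofuran-2-yl]-2-(tributylstannyl)hepta-2,5-dienoate | C=CC[C@@]1(C)OC(=CC1=O)/C(C)=C\[C@@H](O[Si](C)(C)C(C)(C)C)/C=C(\C(=O)OC)[Sn](CCCC)(CCCC)CCCC
F4 | step 9 | methyl (2E,4R,5Z)-4-[(tert-butyldimethylsilyl)oxy]-2-iodo-6-[(5R)-5-methyl-4-oxo-5-(prop-2-en-1-yl)-4,5-dihydrofuran-2-yl]hepta-2,5-dienoate | C=CC[C@@]1(C)OC(=CC1=O)/C(C)=C\[C@@H](O[Si](C)(C)C(C)(C)C)/C=C(\C(=O)OC)I
F5 | step 7 | methyl (5Z)-4-hydroxy-6-[(5R)-5-methyl-4-oxo-5-(prop-2-en-1-yl)-4,5-dihydrofuran-2-yl]hept-5-en-2-ynoate (mixture of C4 epimers) | C=CC[C@@]1(C)OC(=CC1=O)/C(C)=C\C(O)C#CC(=O)OC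
F6 | step 7 | methyl (4S,5Z)-4-(acetyloxy)-6-[(5R)-5-methyl-4-oxo-5-(prop-2-en-1-yl)-4,5-dihydrofuran-2-yl]hept-5-en-2-ynoate | C=CC[C@@]1(C)OC(=CC1=O)/C(C)=C\[C@H](OC(C)=O)C#CC(=O)OC
A1 | direct plan | S-ethyl (2R)-3-[(2S)-4-(bromomethyl)-5-oxo-2,5-dihydrofuran-2-yl]-2-hydroxy-2-methylpropanethioate | CCSC(=O)[C@](C)(O)C[C@H]1C=C(CBr)C(=O)O1
A2 | direct plan | (1R,2Z)-1-{(2S,3R)-2-[(2R)-3-(ethylsulfanyl)-2-hydroxy-2-methyl-3-oxopropyl]-4-methylidene-5-oxooxolan-3-yl}-3-methylpent-2-en-4-yn-1-yl (2S)-2-methyloxirane-2-carboxylate | C=C1C(=O)O[C@@H](C[C@@](C)(O)C(=O)SCC)[C@@H]1[C@H](OC(=O)[C@]2(C)CO2)/C=C(C)\C#C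
A3 | direct plan | (6R,7R,8S,10R,4Z)-10-hydroxy-6-[(2S)-2-methyloxirane-2-carbonyloxy]-1-oxogermacra-4,11(13)-dien-2-yn-8,12-olide | C=C1C(=O)O[C@H]2C[C@@](C)(O)C(=O)C#C/C(C)=C\[C@@H](OC(=O)[C@]3(C)CO3)[C@H]12
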